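The readings were generated by integration with constants of no real substance; noise was put on by code.

No constant of this scheme is given to me, so I have to read what matters for the row from the three earlier runs.

all flasks: solid substrate 0.50 M

| run | coupling partner | catalyst | remark | time |
|---|---|---|---|---|
| green | 0.55 M | 0.053 mM | run made earlier |  |
| ochre | 0.55 M | 0.58 mM | run made earlier |  |
| amber | 0.55 M | 4.3 mM | run made earlier |  |
| larch | 0.550 M | 0.060 mM |  | 6.0 min |
| oak | 0.550 M | 0.20 mM |  | 6.0 min |
| elm | 0.550 M | 0.60 mM |  | 6.0 min |
| cedar | 0.550 M | 1.5 mM |  | 6.0 min |
| alder | 0.550 M | 5.0 mM |  | 6.0 min |

| run | time / min | target / % | solid substrate / % |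
|---|---|---|---|
| green | 0.417 | 1.1 | 97.5 |
| green | 1.00 | 2.0 | 92.4 |
| green | 2.00 | 4.0 | 84.4 |
| green | 3.00 | 5.2 | 76.8 |
| ochre | 0.833 | 2.5 | 93.6 |
| ochre | 1.50 | 3.2 | 88.9 |
| ochre | 2.50 | 4.7 | 81.0 |
| ochre | 3.00 | 5.9 | 77.3 |
| amber | 0.250 | 0.5 | 98.7 |
| amber | 0.500 | 0.7 | 95.8 |
| amber | 1.33 | 2.2 | 89.9 |
| amber | 3.00 | 4.9 | 77.5 |

(scatter of a reading: 0.5 percentage points)

- solid substrate is a solid; its amount is given per volume of the solution
- reactions considered so far: starting material + coupling partner <-> target; starting material + coupling partner <-> isomer of the product; target + catalyst <-> isomer of the product + catalyst; solid substrate <-> starting material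
- at the start none of the solid substrate is in solution
- "hardly changes" means that all values lie within two and a half points (for a concentration: within two and a half percent of the largest)

* amount of target at the end, in percent of the solid substrate charged for larch, oak, elm, cedar, alder, in this order
* the shape of the row from first to last (rises all the way / falls, then rises / hardly changes / falls all the way / rises, then falls)

I follow one molecule of target after it forms: it stays target, goes back to starting material and coupling partner, or the catalyst turns it into isomer of the product. Solid substrate at 3.00 min reads 76.8% in green and 77.5% in amber, so I take the feed as the same in every flask and look at the catalyst's fork, leaving the way back out of my reckoning. I reckon there with two times: the mean age of target, and how long target lasts against the catalyst.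

Target grows nearly linearly, so if none goes back, its mean age at 3.00 min is 1.50 min. Amber reads 4.9% of target there and green 5.2%, a loss share of 5.77%. With a scatter of 0.5 percentage points per reading, this figure is also compatible with no loss. I treat the drain as pseudo-first-order, proportional to catalyst, and neglect it in green. Mean age over loss share then gives 26.0 min for amber. Scaled by catalyst, this is the drain time, the mean time target lasts against the catalyst: 22.4 min in alder and 1860 min in larch.

Green's slope gives 10.4% of target at 6.0 min without drain. Alder's mean age of 3.00 min against its drain time takes that down, so I commit to 10.4% in larch and 9.01% in alder.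

The forecast gives 10.5% in larch and 9.5% in alder, a smaller fall than mine, and says the row hardly changes, since "Any catalysed target-to-isomer drain is therefore weak".

    starting material + coupling partner ⇌ target (K = 1.80 M⁻¹, k = 8.40 M⁻¹ min⁻¹)
    starting material + coupling partner ⇌ isomer of the product (K = 3.90 M⁻¹, k = 4.30 M⁻¹ min⁻¹)
    target + catalyst ⇌ isomer of the product + catalyst, rate k3*[catalyst]*[target] forward; the back reaction follows from the equilibrium constant (k = 12.0 M⁻¹ min⁻¹)
    solid substrate ⇌ starting material, rate k4*(cs4 - [starting material]) while solid is left; crystals form when [starting material] > cs4 (solubility = 0.430 M, k = 0.0920 min⁻¹)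

The flasks give 9.93% in larch and 9.91% in alder, so the row hardly changes, and the fall is 0.02 points against my 1.4 points. The passing of target into isomer of the product makes no difference to target in alder. By its back step alone, target returns to starting material and coupling partner in a mean time of 0.214 min, far shorter than my drain time of 22.4 min in alder and 1860 min in larch.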